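**Retrosynthetic overview**
1. Target 27 ← fluoride cleavage of 2-(trimethylsilyl)ethyl ester 26 ← methylenation of 7α-acetoxy-8-ketone 25 ← α-oxygenation of decalone 22.
2. Ring B (made last) ← one-carbon ring expansion of trans-hydrindanone 14: C10 shifts from C8 to a new carbon C9, and the enolate so formed is alkylated with dienyl bromide 17 (from enynol 15).
3. Five-membered ring of 14 ← ring-closing metathesis of an allyl group (C6, C7) with a 1-silylvinyl group (C8, masked ketone).
4. C4 (methyl and carboxyl) ← ring-A ketone → enol triflate → carbonylation → conjugate reduction/methylation.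
5. Ring A with C5/C10 ← asymmetric conjugate addition to 3-methylcyclohex-2-en-1-one 1 with allyl trapping. Ring order: A (bought), five-membered ring, then ring B by expansion.

Assumption: 1, 2, 3 and 15 are taken as commercial; labdane numbering (C1–C20) is used for locants in the explanations.

**Step 1**
Reactants: 1 3-methylcyclohex-2-en-1-one; 2 ethynyltrimethylsilane; 3 allyl acetate
Product: 6 (2R,3S)-2-allyl-3-methyl-3-[1-(trimethylsilyl)vinyl]cyclohexan-1-one, via vinylalane 4 (not isolated), via aluminium enolate 5 (not isolated)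
Conditions: 2, i-Bu2AlH, hexane, 55 °C; then 1, Cu(OTf)2 (5 mol %), chiral sulfonate-bearing imidazolinium salt (carbene precursor, 5 mol %, the enantiomer giving the S quaternary carbon), THF, −15 °C; then 3, Pd(PPh3)4 (5 mol %), rt
Reagents that add atoms: none
Why: Copper–carbene-catalysed asymmetric conjugate addition of the α-silylvinylalane sets quaternary C10, and Tsuji–Trost allylation of the regiodefined aluminium enolate enters anti to the bulky silylvinyl group, so allyl is cis to methyl (the later trans ring fusion).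

**Step 2**
Reactants: 6 (2R,3S)-2-allyl-3-methyl-3-[1-(trimethylsilyl)vinyl]cyclohexan-1-one
Product: 8 (5S,6R)-6-allyl-5-methyl-5-[1-(trimethylsilyl)vinyl]cyclohex-1-en-1-yl trifluoromethanesulfonate, via lithium enolate 7 (not isolated)
Conditions: LiN(i-Pr)2, THF, −78 °C; then PhNTf2, −78 → 0 °C
Reagents that add atoms: N-phenylbis(trifluoromethanesulfonimide), O=S(=O)(N(c1ccccc1)S(=O)(=O)C(F)(F)F)C(F)(F)F
Why: Kinetic deprotonation takes the CH2 proton (the tertiary α-H beside the quaternary carbon is shielded) and O-triflation gives the enol triflate; no stereocentre is touched.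

**Step 3**
Reactants: 8 (5S,6R)-6-allyl-5-methyl-5-[1-(trimethylsilyl)vinyl]cyclohex-1-en-1-yl trifluoromethanesulfonate
Product: 9 2-(trimethylsilyl)ethyl (5S,6S)-6-allyl-5-methyl-5-[1-(trimethylsilyl)vinyl]cyclohex-1-ene-1-carboxylate
Conditions: Pd(OAc)2 (5 mol %), PPh3, CO (1 atm), Me3SiCH2CH2OH (5 equiv), Et3N, DMF, 50 °C
Reagents that add atoms: carbon monoxide, [C-]#[O+]; 2-(trimethylsilyl)ethanol, C[Si](C)(C)CCO
Why: Palladium-catalysed alkoxycarbonylation of the enol triflate brings in C19 as a fluoride-cleavable ester; excess alcohol traps the acyl-palladium before it can insert the allyl group.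

**Step 4**
Reactants: 9 2-(trimethylsilyl)ethyl (5S,6S)-6-allyl-5-methyl-5-[1-(trimethylsilyl)vinyl]cyclohex-1-ene-1-carboxylate
Product: 10 2-(trimethylsilyl)ethyl (3aS,7aS)-7a-methyl-1-(trimethylsilyl)-3a,6,7,7a-tetrahydro-3H-indene-4-carboxylate
Conditions: Mo(=CHCMe2Ph)(=N-2,6-i-Pr2C6H3)[OCMe(CF3)2]2 (10 mol %), benzene, 60 °C
Reagents that add atoms: none
Why: Ring-closing olefin metathesis of the 1,6-diene closes the cyclopentene (the molybdenum alkylidene is chosen for the hindered 1,1-disubstituted silylalkene); the trans fusion is already fixed and the enoate alkene is inert.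

**Step 5**
Reactants: 10 2-(trimethylsilyl)ethyl (3aS,7aS)-7a-methyl-1-(trimethylsilyl)-3a,6,7,7a-tetrahydro-3H-indene-4-carboxylate
Product: 12 2-(trimethylsilyl)ethyl (3aS,4S,7aS)-4,7a-dimethyl-1-(trimethylsilyl)-3a,4,5,6,7,7a-hexahydro-3H-indene-4-carboxylate, via lithium ester enolate 11 (not isolated)
Conditions: LiBH(s-Bu)3, THF, −78 °C; then MeI, HMPA, −78 → 0 °C
Reagents that add atoms: iodomethane, CI
Why: Conjugate hydride reduction followed by enolate C-methylation (reductive alkylation); MeI enters from the α face, away from the axial angular methyl, giving equatorial methyl and axial ester at C4 (S).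

**Step 6**
Reactants: 12 2-(trimethylsilyl)ethyl (3aS,4S,7aS)-4,7a-dimethyl-1-(trimethylsilyl)-3a,4,5,6,7,7a-hexahydro-3H-indene-4-carboxylate
Product: 14 2-(trimethylsilyl)ethyl (3aR,4S,7aS)-4,7a-dimethyl-1-oxooctahydro-1H-indene-4-carboxylate, via epoxysilane 13 (not isolated)
Conditions: m-CPBA, NaHCO3, CH2Cl2, 0 °C; aq. Na2S2O3; then 10% aq. H2SO4, MeOH, 40 °C
Reagents that add atoms: water, O
Why: Peracid epoxidation of the vinylsilane, then acid hydrolysis of the α,β-epoxysilane (water opens at the silicon-bearing carbon, Peterson-type loss of Me3SiOH) places the ketone at C8; the carbonyl oxygen comes from water and no stereocentre is formed.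

**Step 7**
Reactants: 15 (E)-3-methylpent-2-en-4-yn-1-ol
Product: 16 (E)-3-methylpenta-2,4-dien-1-ol
Conditions: H2 (1 atm), Pd/CaCO3 poisoned with Pb(OAc)2, quinoline, EtOAc, rt
Reagents that add atoms: none
Why: Lindlar semi-hydrogenation stops the terminal alkyne at the vinyl group and leaves the E trisubstituted alkene as bought.

**Step 8**
Reactants: 16 (E)-3-methylpenta-2,4-dien-1-ol
Product: 17 (E)-5-bromo-3-methylpenta-1,3-diene
Conditions: PBr3 (0.4 equiv), Et2O, −20 °C; used at once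
Reagents that add atoms: phosphorus tribromide, BrP(Br)Br
Why: Bromination of the primary allylic alcohol via its phosphite ester (SN2); low temperature keeps the E geometry and avoids allylic transposition.

**Step 9**
Reactants: 14 2-(trimethylsilyl)ethyl (3aR,4S,7aS)-4,7a-dimethyl-1-oxooctahydro-1H-indene-4-carboxylate; 17 (E)-5-bromo-3-methylpenta-1,3-diene
Product: 22 2-(trimethylsilyl)ethyl (1S,4aS,5R,8aR)-1,4a-dimethyl-5-[(2E)-3-methylpenta-2,4-dien-1-yl]-6-oxodecahydronaphthalene-1-carboxylate, via dibromomethyl alkoxide 18 (not isolated), via oxido carbenoid 19 (not isolated), via decalone lithium enolate 20 (not isolated), via axial C9 epimer 21 (not isolated)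
Conditions: CH2Br2, lithium 2,2,6,6-tetramethylpiperidide, THF, −95 °C, then 14; t-BuLi (2.1 equiv), −95 → −40 °C; then 17, DMPU, −78 → 0 °C; then NaOMe (cat.), MeOH, 40 °C
Reagents that add atoms: dibromomethane, BrCBr
Why: Proposed new method: a one-flask carbenoid ring expansion and enolate alkylation on an α-quaternary trans-hydrindanone. LiCHBr2 adds to the C8 ketone and Br/Li exchange gives a β-oxido carbenoid; the bond to the more electron-rich quaternary C10 is expected to shift to the electron-poor carbenoid carbon (retention at C10, loss of LiBr), which inserts C9 between C8 and C10 and forms ring B. C9 is born as the carbon of a regiodefined lithium enolate, which the dienyl bromide C-alkylates before it can equilibrate; methoxide then settles C9 to the equatorial side chain (R in 22). The closest known reaction types are the β-oxido carbenoid one-carbon ring enlargement of simple cycloalkanones (a Tiffeneau–Demjanov-like semipinacol shift) and regiospecific enolate alkylation.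

**Step 10**
Reactants: 22 2-(trimethylsilyl)ethyl (1S,4aS,5R,8aR)-1,4a-dimethyl-5-[(2E)-3-methylpenta-2,4-dien-1-yl]-6-oxodecahydronaphthalene-1-carboxylate
Product: 25 2-(trimethylsilyl)ethyl (1S,4aS,5R,7R,8aR)-7-acetoxy-1,4a-dimethyl-5-[(2E)-3-methylpenta-2,4-dien-1-yl]-6-oxodecahydronaphthalene-1-carboxylate, via potassium enolate 23 (not isolated), via potassium alkoxide 24 (not isolated)
Conditions: KN(SiMe3)2, THF, −78 °C; 2-(benzenesulfonyl)-3-phenyloxaziridine, −78 °C; then Ac2O, DMAP, −78 °C → rt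
Reagents that add atoms: 2-(benzenesulfonyl)-3-phenyloxaziridine, O=S(=O)(c1ccccc1)N1OC1c1ccccc1; acetic anhydride, CC(=O)OC(C)=O
Why: Kinetic enolisation goes to C7 (the C9–H is tertiary and shielded); Davis enolate hydroxylation by axial attack on the open α face gives the 7α (axial, R) oxygen, and the alkoxide is acetylated in the flask.

**Step 11**
Reactants: 25 2-(trimethylsilyl)ethyl (1S,4aS,5R,7R,8aR)-7-acetoxy-1,4a-dimethyl-5-[(2E)-3-methylpenta-2,4-dien-1-yl]-6-oxodecahydronaphthalene-1-carboxylate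
Product: 26 2-(trimethylsilyl)ethyl (1S,4aR,5R,7R,8aR)-7-acetoxy-1,4a-dimethyl-6-methylidene-5-[(2E)-3-methylpenta-2,4-dien-1-yl]decahydronaphthalene-1-carboxylate
Conditions: Zn, CH2Br2, TiCl4, THF/CH2Cl2, 0 °C → rt
Reagents that add atoms: dibromomethane, BrCBr
Why: Takai–Lombardo methylenation uses a non-basic gem-dimetallic reagent, so the hindered ketone is methylenated without epimerising C7 or C9 and without touching the esters.

**Step 12**
Reactants: 26 2-(trimethylsilyl)ethyl (1S,4aR,5R,7R,8aR)-7-acetoxy-1,4a-dimethyl-6-methylidene-5-[(2E)-3-methylpenta-2,4-dien-1-yl]decahydronaphthalene-1-carboxylate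
Product: 27 (1S,4aR,5R,7R,8aR)-7-acetoxy-1,4a-dimethyl-6-methylidene-5-[(2E)-3-methylpenta-2,4-dien-1-yl]decahydronaphthalene-1-carboxylic acid (7α-acetoxy-labda-8(17),12E,14-trien-19-oic acid)
Conditions: n-Bu4NF, THF, 0 °C → rt; aq. NH4Cl
Reagents that add atoms: none
Why: Fluoride attack on silicon fragments the 2-(trimethylsilyl)ethyl ester (β-elimination to ethene and Me3SiF), freeing the hindered axial acid without hydrolytic conditions that would cleave the allylic acetate.

**Compound list**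
1 | 3-methylcyclohex-2-en-1-one | CC1=CC(=O)CCC1 | starting material
2 | ethynyltrimethylsilane | C#C[Si](C)(C)C | starting material
3 | allyl acetate | C=CCOC(C)=O | starting material
4 | diisobutyl[1-(trimethylsilyl)vinyl]aluminium | C=C([Si](C)(C)C)[Al](CC(C)C)CC(C)C | intermediate
5 | diisobutylaluminium (S)-3-methyl-3-[1-(trimethylsilyl)vinyl]cyclohex-1-en-1-olate | C[C@]1(C(=C)[Si](C)(C)C)CCCC(O[Al](CC(C)C)CC(C)C)=C1 | intermediate
6 | (2R,3S)-2-allyl-3-methyl-3-[1-(trimethylsilyl)vinyl]cyclohexan-1-one (allyl cis to methyl) | C=CC[C@H]1C(=O)CCC[C@]1(C)C(=C)[Si](C)(C)C | intermediate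
7 | lithium (5S,6R)-6-allyl-5-methyl-5-[1-(trimethylsilyl)vinyl]cyclohex-1-en-1-olate | C=CC[C@H]1C([O-])=CCC[C@]1(C)C(=C)[Si](C)(C)C.[Li+] | intermediate
8 | (5S,6R)-6-allyl-5-methyl-5-[1-(trimethylsilyl)vinyl]cyclohex-1-en-1-yl trifluoromethanesulfonate | C=CC[C@H]1C(OS(=O)(=O)C(F)(F)F)=CCC[C@]1(C)C(=C)[Si](C)(C)C | intermediate
9 | 2-(trimethylsilyl)ethyl (5S,6S)-6-allyl-5-methyl-5-[1-(trimethylsilyl)vinyl]cyclohex-1-ene-1-carboxylate | C=CC[C@H]1C(C(=O)OCC[Si](C)(C)C)=CCC[C@]1(C)C(=C)[Si](C)(C)C | intermediate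
10 | 2-(trimethylsilyl)ethyl (3aS,7aS)-7a-methyl-1-(trimethylsilyl)-3a,6,7,7a-tetrahydro-3H-indene-4-carboxylate (trans-fused) | C[Si](C)(C)C1=CC[C@@H]2[C@]1(C)CCC=C2C(=O)OCC[Si](C)(C)C | intermediate
11 | lithium ester enolate from 1,4-hydride addition to 10 (exocyclic C4=C(OLi)OR) | C[Si](C)(C)C1=CC[C@@H]2[C@]1(C)CCCC2=C([O-])OCC[Si](C)(C)C.[Li+] | intermediate
12 | 2-(trimethylsilyl)ethyl (3aS,4S,7aS)-4,7a-dimethyl-1-(trimethylsilyl)-3a,4,5,6,7,7a-hexahydro-3H-indene-4-carboxylate | C[Si](C)(C)C1=CC[C@@H]2[C@]1(C)CCC[C@]2(C)C(=O)OCC[Si](C)(C)C | intermediate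
13 | α-epoxide of 12 at the silylalkene (oxygen anti to the angular methyl) | C[Si](C)(C)[C@]12[C@H](O1)C[C@@H]1[C@]2(C)CCC[C@]1(C)C(=O)OCC[Si](C)(C)C | intermediate
14 | 2-(trimethylsilyl)ethyl (3aR,4S,7aS)-4,7a-dimethyl-1-oxooctahydro-1H-indene-4-carboxylate (trans-hydrindanone) | O=C1CC[C@@H]2[C@]1(C)CCC[C@]2(C)C(=O)OCC[Si](C)(C)C | intermediate
15 | (E)-3-methylpent-2-en-4-yn-1-ol | OC/C=C(C)/C#C | starting material
16 | (E)-3-methylpenta-2,4-dien-1-ol | OC/C=C(C)/C=C | intermediate
17 | (E)-5-bromo-3-methylpenta-1,3-diene | BrC/C=C(C)/C=C | intermediate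
18 | lithium alkoxide of the 1-(dibromomethyl) carbinol of 14 (CHBr2 on the α face) | [Li+].[O-][C@@]1(C(Br)Br)CC[C@@H]2[C@]1(C)CCC[C@]2(C)C(=O)OCC[Si](C)(C)C | intermediate
19 | β-oxido carbenoid, the bromo(lithio)methyl lithium alkoxide | [Li+].[O-][C@@]1(C([Li])Br)CC[C@@H]2[C@]1(C)CCC[C@]2(C)C(=O)OCC[Si](C)(C)C | intermediate
20 | lithium C8(O)=C9 enolate of the ring-expanded trans-decalone | C1=C([O-])CC[C@@H]2[C@]1(C)CCC[C@]2(C)C(=O)OCC[Si](C)(C)C.[Li+] | intermediate
21 | 2-(trimethylsilyl)ethyl (1S,4aS,5S,8aR)-1,4a-dimethyl-5-[(2E)-3-methylpenta-2,4-dien-1-yl]-6-oxodecahydronaphthalene-1-carboxylate (axial side chain) | C=C/C(C)=C/C[C@@H]1C(=O)CC[C@@H]2[C@]1(C)CCC[C@]2(C)C(=O)OCC[Si](C)(C)C | intermediate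
22 | 2-(trimethylsilyl)ethyl (1S,4aS,5R,8aR)-1,4a-dimethyl-5-[(2E)-3-methylpenta-2,4-dien-1-yl]-6-oxodecahydronaphthalene-1-carboxylate | C=C/C(C)=C/C[C@H]1C(=O)CC[C@@H]2[C@]1(C)CCC[C@]2(C)C(=O)OCC[Si](C)(C)C | intermediate
23 | potassium C7=C8 enolate of 22 | C=C/C(C)=C/C[C@H]1C([O-])=CC[C@@H]2[C@]1(C)CCC[C@]2(C)C(=O)OCC[Si](C)(C)C.[K+] | intermediate
24 | potassium alkoxide of the 7α-hydroxy-8-ketone | C=C/C(C)=C/C[C@H]1C(=O)[C@H]([O-])C[C@@H]2[C@]1(C)CCC[C@]2(C)C(=O)OCC[Si](C)(C)C.[K+] | intermediate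
25 | 2-(trimethylsilyl)ethyl (1S,4aS,5R,7R,8aR)-7-acetoxy-1,4a-dimethyl-5-[(2E)-3-methylpenta-2,4-dien-1-yl]-6-oxodecahydronaphthalene-1-carboxylate | C=C/C(C)=C/C[C@H]1C(=O)[C@H](OC(C)=O)C[C@@H]2[C@]1(C)CCC[C@]2(C)C(=O)OCC[Si](C)(C)C | intermediate
26 | 2-(trimethylsilyl)ethyl (1S,4aR,5R,7R,8aR)-7-acetoxy-1,4a-dimethyl-6-methylidene-5-[(2E)-3-methylpenta-2,4-dien-1-yl]decahydronaphthalene-1-carboxylate | C=C/C(C)=C/C[C@H]1C(=C)[C@H](OC(C)=O)C[C@@H]2[C@]1(C)CCC[C@]2(C)C(=O)OCC[Si](C)(C)C | intermediate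
27 | (1S,4aR,5R,7R,8aR)-7-acetoxy-1,4a-dimethyl-6-methylidene-5-[(2E)-3-methylpenta-2,4-dien-1-yl]decahydronaphthalene-1-carboxylic acid | C=C/C(C)=C/C[C@H]1C(=C)[C@H](OC(C)=O)C[C@@H]2[C@]1(C)CCC[C@]2(C)C(=O)O | target

**Step count:** 12 steps in total; longest linear sequence 10 steps (steps 1–6 and 9–12).

**Steps most likely to fail**

Step 9 (the proposed new step; the risk is that the CH2 carbon C7 migrates instead of quaternary C10, or that the hindered enolate alkylates poorly). The fallback uses the known β-hydroxy selenide ring enlargement, sets out from 14 (and 17) and comes back at 22. Bis(phenylselanyl)methane is deprotonated with LiN(i-Pr)2 (THF, −78 °C) and alkylated with 17 to give the selenoacetal (3E)-4-methyl-1,1-bis(phenylselanyl)hexa-3,5-diene F1. n-BuLi (THF, −78 °C) cleaves one C–Se bond to the α-selanyl alkyllithium F2, which adds to the hindered ketone of 14 to give the β-hydroxy selenide F3. AgBF4 on Al2O3 in CH2Cl2 ionises the C–Se bond and the more substituted neighbour C10 shifts (semipinacol ring expansion), so the side chain arrives already attached to C9. NaOMe in MeOH then equilibrates C9 to give 22.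

Step 4 (the 1,1-disubstituted silylalkene next to a quaternary carbon may not enter the metathesis). The fallback sets out from 9 and comes back at 14. CF3CO2H in CH2Cl2 removes the vinylic silyl group to give the vinyl triene F4. Second-generation Grubbs catalyst RuCl2(=CHPh)(PCy3)(H2IMes) closes the now unhindered diene to the cyclopentene F5. LiBH(s-Bu)3 then MeI, as in step 5, gives the C4-methylated ester F6. Photo-oxygenation (O2, hν, tetraphenylporphyrin) is an ene reaction that can take an allylic hydrogen only from C6, so oxygen is delivered to C8 as the allylic hydroperoxide F7. Ac2O and pyridine dehydrate it to the cyclopentenone F8, and H2 over Pd/C saturates the C6–C7 bond to give 14.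

Step 11 (the ketone is flanked by C7–OAc and the C9 side chain, and zinc may reductively remove the α-acetoxy group). The fallback sets out from 22 and comes back at 26, with the order of events inverted. Wittig methylenation of 22 (Ph3PCH3Br, KOt-Bu, toluene, 80 °C) gives the exocyclic alkene F9. Allylic hydroxylation with SeO2 (cat.) and t-BuOOH in CH2Cl2 is expected to give the axial 7α-alcohol F10 on this trans-decalin; competing oxidation of the side-chain diene is the risk here. Ac2O, pyridine and DMAP then give 26.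

**Further compounds**
F1 | step 9 | (3E)-4-methyl-1,1-bis(phenylselanyl)hexa-3,5-diene | C=C/C(C)=C/CC([Se]c1ccccc1)[Se]c1ccccc1
F2 | step 9 | [(3E)-4-methyl-1-(phenylselanyl)hexa-3,5-dien-1-yl]lithium | [Li]C(C/C=C(C)/C=C)[Se]c1ccccc1
F3 | step 9 | β-hydroxy selenide from F2 and 14 (8β-OH; C9 epimers) | C=C/C(C)=C/CC([Se]c1ccccc1)[C@]1(O)CC[C@@H]2[C@]1(C)CCC[C@]2(C)C(=O)OCC[Si](C)(C)C
F4 | step 4 | 2-(trimethylsilyl)ethyl 6-allyl-5-methyl-5-vinylcyclohex-1-ene-1-carboxylate (configuration as in 9) | C=CC[C@H]1C(C(=O)OCC[Si](C)(C)C)=CCC[C@]1(C)C=C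
F5 | step 4 | 2-(trimethylsilyl)ethyl 7a-methyl-3a,6,7,7a-tetrahydro-3H-indene-4-carboxylate (trans-fused) | C1=CC[C@@H]2[C@]1(C)CCC=C2C(=O)OCC[Si](C)(C)C
F6 | step 4 | 2-(trimethylsilyl)ethyl 4,7a-dimethyl-3a,4,5,6,7,7a-hexahydro-3H-indene-4-carboxylate (configuration as in 12) | C1=CC[C@@H]2[C@]1(C)CCC[C@]2(C)C(=O)OCC[Si](C)(C)C
F7 | step 4 | allylic 1α-hydroperoxide with the 2,3-alkene (indene numbering) | OO[C@@H]1C=C[C@@H]2[C@]1(C)CCC[C@]2(C)C(=O)OCC[Si](C)(C)C
F8 | step 4 | cyclopentenone, the 2,3-didehydro derivative of 14 | O=C1C=C[C@@H]2[C@]1(C)CCC[C@]2(C)C(=O)OCC[Si](C)(C)C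
F9 | step 11 | 2-(trimethylsilyl)ethyl ester of labda-8(17),12E,14-trien-19-oic acid | C=C/C(C)=C/C[C@H]1C(=C)CC[C@@H]2[C@]1(C)CCC[C@]2(C)C(=O)OCC[Si](C)(C)C
F10 | step 11 | 2-(trimethylsilyl)ethyl ester of 7α-hydroxy-labda-8(17),12E,14-trien-19-oic acid | C=C/C(C)=C/C[C@H]1C(=C)[C@H](O)C[C@@H]2[C@]1(C)CCC[C@]2(C)C(=O)OCC[Si](C)(C)C
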